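**Retrosynthetic overview**
- Feature: C7a (bonded to N1) and C3a (bonded to C3) are adjacent carbons of the benzene ring, and the C4 bromine sits next to C3a. The carbocycle can therefore enter as 3,5-dibromobenzyne (triple bond C3a≡C7a), and the flanking bromine decides which end takes nitrogen.
- C2-Br and C3-Br are removed last. They come from 4,6-dibromoindole-2-carboxylic acid by C3 bromination and ipso bromodecarboxylation at C2, and the acid comes from its methyl ester.
- The indole ester comes from the N-tosylindoline-2-carboxylate by loss of toluenesulfinate, so the tosyl group serves as both N-activator and internal oxidant.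
- Key disconnection: N1-C7a and C3-C3a are cut together. This gives an o-silylaryl triflate (from 2,4,6-tribromophenol) and methyl 2-(tosylamino)acrylate (from serine methyl ester and TsCl).
- Ring order: the benzene ring is bought. The five-membered ring is the only ring built (step 5) and is aromatised in step 6.

Key step: step 5

Assumption: serine methyl ester is used as its commercial hydrochloride. The target is achiral, so neither the serine configuration nor the racemic C2 of the indoline matters.

**Step 1**
Reactants: 1 2,4,6-tribromophenol
Product: 2 trimethyl(2,4,6-tribromophenoxy)silane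
Conditions: (Me3Si)2NH (0.75 equiv), THF, reflux; concentrate, use crude
Reagents that add atoms: hexamethyldisilazane, C[Si](C)(C)N[Si](C)(C)C
Why: O-silylation of an acidic phenol with hexamethyldisilazane is fast and forms only a volatile by-product, so the moisture-sensitive silyl ether can be carried on without purification.

**Step 2**
Reactants: 2 trimethyl(2,4,6-tribromophenoxy)silane
Product: 5 2,4-dibromo-6-(trimethylsilyl)phenyl trifluoromethanesulfonate, via aryllithium 3 (not isolated), via lithium phenoxide 4 (not isolated)
Conditions: n-BuLi (1.05 equiv), THF, −100 → −78 °C; then Tf2O (1.2 equiv), −100 → −78 °C; aq NaHCO3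
Reagents that add atoms: trifluoromethanesulfonic anhydride, O=S(=O)(C(F)(F)F)OS(=O)(=O)C(F)(F)F
Why: Bromine-lithium exchange should be fastest at one of the two equivalent bromines ortho to oxygen (inductive activation and O-Li coordination), the aryllithium has no ortho leaving group and undergoes the retro-Brook 1,3 O-to-C silyl shift driven by phenoxide formation, and the phenoxide is trapped by Tf2O, which is the standard route from o-bromophenols to o-silylaryl triflates.

**Step 3**
Reactants: 6 L-serine methyl ester hydrochloride; 7 p-toluenesulfonyl chloride
Product: 8 methyl N-tosyl-L-serinate, (S)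
Conditions: Et3N (2.2 equiv), CH2Cl2, 0 °C → rt
Reagents that add atoms: none
Why: N-sulfonylation of the primary amine outruns O-sulfonylation of the alcohol when one equivalent of TsCl is used at 0 °C, and the retained (S) centre is erased in the next step.

**Step 4**
Reactants: 8 methyl N-tosyl-L-serinate
Product: 10 methyl 2-(tosylamino)acrylate, via O-mesylate 9 (not isolated)
Conditions: MsCl (1.2 equiv), Et3N (3 equiv), CH2Cl2, 0 °C → rt; use promptly, store cold
Reagents that add atoms: none
Why: O-mesylation followed by amine-induced E1cB β-elimination across the acidic α-C-H is the standard dehydration of N-acceptor-protected serine esters to dehydroalanine esters.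

**Step 5**
Reactants: 5 2,4-dibromo-6-(trimethylsilyl)phenyl trifluoromethanesulfonate (1.0 equiv); 10 methyl 2-(tosylamino)acrylate (1.5 equiv)
Product: 12 methyl 4,6-dibromo-1-tosylindoline-2-carboxylate (racemic), via 3,5-dibromobenzyne 11 (not isolated)
Conditions: Bu4N[Ph3SiF2] (1.5 equiv), THF (0.1 M), 23 °C
Reagents that add atoms: none
Why: Fluoride attacks silicon of 5 and triflate leaves, releasing 3,5-dibromobenzyne 11 at ambient temperature where both C-Br bonds and the ester are inert; the sulfonamide nitrogen of 10 (deprotonated by fluoride or by the product enolate, so that proton transfer runs as a chain) adds to the aryne and the resulting aryl anion adds to the acrylate CH2, so N1-C7a and C3-C3a form in one operation. The closest known reaction type is the fluoride-triggered aryne annulation of N-acceptor-substituted 2-aminoacrylates to indoline-2-carboxylates, supported by the N-arylation of sulfonamides with o-silylaryl triflates and by the use of arynes carrying a flanking bromine in such annulations. The five-membered ring closes stepwise by a formally 5-endo-trig conjugate addition, which is feasible because the in-plane sp2 carbanion sits next to the N-bound acceptor and the ester enolate is a strong thermodynamic sink. The only new stereocentre, C2, arises from uncontrolled protonation of that enolate, so 12 is racemic, which does not matter because C2 becomes sp2 in step 6. The selectivity needed is the orientation of nitrogen addition: the bromine beside one aryne carbon distorts the triple bond and inductively stabilises charge on the adjacent carbon, so nitrogen should attack the remote carbon (future C7a) and the bromines end at C4 and C6 and not at C5 and C7, the second bromine being too remote to exert more than a weak bias. Keeping 5 as the limiting component leaves no aryne to N-arylate any indole ester formed early by sulfinate loss from the enolate, and such material is simply carried into step 6.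

**Step 6**
Reactants: 12 methyl 4,6-dibromo-1-tosylindoline-2-carboxylate
Product: 14 methyl 4,6-dibromo-1H-indole-2-carboxylate, via 3H-indole tautomer 13 (not isolated)
Conditions: DBU (2.5 equiv), MeCN, 60 °C
Reagents that add atoms: none
Why: Deprotonation at C2 (α to the ester) triggers E1cB expulsion of p-toluenesulfinate from nitrogen and the 3H-indole tautomerises to the aromatic 1H-indole, a known redox-neutral aromatisation of cyclic N-sulfonyl α-amino esters that leaves aryl bromides untouched.

**Step 7**
Reactants: 14 methyl 4,6-dibromo-1H-indole-2-carboxylate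
Product: 16 4,6-dibromo-1H-indole-2-carboxylic acid, via lithium carboxylate 15 (not isolated)
Conditions: LiOH·H2O (3 equiv), THF-MeOH-H2O, 40 °C; then 1 M HCl to pH 2
Reagents that add atoms: lithium hydroxide, [Li+].[OH-]
Why: Standard saponification of a methyl ester by acyl-oxygen cleavage, under which aryl bromides and the indole N-H are inert.

**Step 8**
Reactants: 16 4,6-dibromo-1H-indole-2-carboxylic acid
Product: 18 2,3,4,6-tetrabromo-1H-indole (target), via 3-bromo acid 17 (not isolated)
Conditions: NBS (2.1 equiv), LiOAc (0.2 equiv), dry DMF, 0 °C → rt, dark; neutral work-up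
Reagents that add atoms: N-bromosuccinimide, O=C1CCC(=O)N1Br
Why: Electrophilic bromination at the most nucleophilic position C3 gives 17, and the second bromonium equivalent ends at C2 ipso to the carboxylate, whose loss as CO2 restores aromaticity (Hunsdiecker-type halodecarboxylation, known for indole-2-carboxylic and pyrrole-2-carboxylic acids), while C5 (between two bromines) and C7 of the deactivated nucleus should stay untouched at this stoichiometry.

**Compound list**
1 | 2,4,6-tribromophenol | Oc1c(Br)cc(Br)cc1Br | starting material
2 | trimethyl(2,4,6-tribromophenoxy)silane | C[Si](C)(C)Oc1c(Br)cc(Br)cc1Br | intermediate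
3 | [3,5-dibromo-2-(trimethylsilyloxy)phenyl]lithium | [Li]c1cc(Br)cc(Br)c1O[Si](C)(C)C | intermediate
4 | lithium 2,4-dibromo-6-(trimethylsilyl)phenoxide | [Li+].[O-]c1c(Br)cc(Br)cc1[Si](C)(C)C | intermediate
5 | 2,4-dibromo-6-(trimethylsilyl)phenyl trifluoromethanesulfonate | C[Si](C)(C)c1cc(Br)cc(Br)c1OS(=O)(=O)C(F)(F)F | intermediate
6 | L-serine methyl ester hydrochloride | COC(=O)[C@@H](N)CO.Cl | starting material
7 | p-toluenesulfonyl chloride | Cc1ccc(cc1)S(Cl)(=O)=O | starting material
8 | methyl N-tosyl-L-serinate, (S) | COC(=O)[C@@H](NS(=O)(=O)c1ccc(C)cc1)CO | intermediate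
9 | methyl O-mesyl-N-tosyl-L-serinate, (S) | COC(=O)[C@@H](NS(=O)(=O)c1ccc(C)cc1)COS(C)(=O)=O | intermediate
10 | methyl 2-(tosylamino)acrylate | C=C(NS(=O)(=O)c1ccc(C)cc1)C(=O)OC | intermediate
11 | 3,5-dibromobenzyne | C1#CC(Br)=CC(Br)=C1 | intermediate
12 | methyl 4,6-dibromo-1-tosylindoline-2-carboxylate (racemic) | COC(=O)C1Cc2c(Br)cc(Br)cc2N1S(=O)(=O)c1ccc(C)cc1 | intermediate
13 | methyl 4,6-dibromo-3H-indole-2-carboxylate | COC(=O)C1=Nc2cc(Br)cc(Br)c2C1 | intermediate
14 | methyl 4,6-dibromo-1H-indole-2-carboxylate | COC(=O)c1cc2c(Br)cc(Br)cc2[nH]1 | intermediate
15 | lithium 4,6-dibromo-1H-indole-2-carboxylate | [Li+].[O-]C(=O)c1cc2c(Br)cc(Br)cc2[nH]1 | intermediate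
16 | 4,6-dibromo-1H-indole-2-carboxylic acid | OC(=O)c1cc2c(Br)cc(Br)cc2[nH]1 | intermediate
17 | 3,4,6-tribromo-1H-indole-2-carboxylic acid | OC(=O)c1[nH]c2cc(Br)cc(Br)c2c1Br | intermediate
18 | 2,3,4,6-tetrabromo-1H-indole | Brc1cc(Br)c2c(Br)c(Br)[nH]c2c1 | target

**Step count**
Total step count: 8.
Longest linear sequence: 6 (steps 1, 2, 5, 6, 7, 8; the serine branch, steps 3, 4, 5, 6, 7, 8, is equally long).

**Steps most likely to fail**

**Step 5.**
- The aryl anion may be protonated by the acidic sulfonamide N-H before the ring closes, which would give plain N-arylation.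
- The anion may expel the neighbouring bromide and pass into a second aryne.
- Nitrogen may add partly at the wrong aryne terminus.
- The acrylate may oligomerise by aza-Michael addition under fluoride.

Fallback, from 5, back at 16: the two bonds are made in separate events. Methyl pyruvate and tosylhydrazide are condensed (MeOH, rt) to methyl pyruvate N-tosylhydrazone F1. With 5, CsF, MeCN, rt, its sulfonamide nitrogen is arylated through the same aryne 11. Here protonation of the aryl anion is the wanted outcome, and it gives methyl 2-[2-(3,5-dibromophenyl)-2-tosylhydrazinylidene]propanoate F2. BF3·OEt2 in refluxing MeCN then runs the Fischer indole synthesis. Its [3,3] shift forms C3-C3a at either of two equivalent ortho positions and gives methyl 4,6-dibromo-1-tosyl-1H-indole-2-carboxylate F3. KOH in aqueous MeOH at reflux cleaves both the N-tosyl group and the ester, and acidification delivers 16.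

**Step 8.**
- The reaction may stall after C3 bromination, because the tribrominated nucleus is a poor partner for the ipso attack.
- The bromoindolenine stage may be diverted oxidatively by adventitious water.
- Ring bromination may continue at C7.

Fallback, from 16, back at 18: decarboxylation and bromination are separated. Protodecarboxylation with Ag2CO3 (10 mol %) and AcOH (5 mol %) in DMSO at 120 °C gives 4,6-dibromo-1H-indole F4. NBS (1 equiv) in DMF at 0 °C gives 3,4,6-tribromo-1H-indole F5. A second equivalent of NBS on silica gel in CH2Cl2 substitutes the free C2-H and gives 18.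

**Step 2.**
- Exchange may compete at the para bromine.
- Butyl may attack silicon of this aryl silyl ether, whose phenoxide is a good leaving group.
- Silyl migration may be incomplete before triflation.

Fallback, from 1, back at 5: the anionic O-to-C shift is replaced by intermolecular C-silylation of a chelation-directed arylmagnesium.
1. MOMCl and i-Pr2NEt in CH2Cl2 give 1,3,5-tribromo-2-(methoxymethoxy)benzene F6.
2. i-PrMgCl·LiCl in THF at −25 °C exchanges an ortho bromine and gives [3,5-dibromo-2-(methoxymethoxy)phenyl]magnesium chloride F7.
3. Me3SiCl, with warming to rt, gives [3,5-dibromo-2-(methoxymethoxy)phenyl]trimethylsilane F8.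
4. HCl in MeOH at rt frees 2,4-dibromo-6-(trimethylsilyl)phenol F9.
5. Tf2O and pyridine in CH2Cl2 at 0 °C give 5.

**Further compounds**
F1 | step 5 | methyl pyruvate N-tosylhydrazone (C=N geometry not defined) | COC(=O)C(C)=NNS(=O)(=O)c1ccc(C)cc1
F2 | step 5 | methyl 2-[2-(3,5-dibromophenyl)-2-tosylhydrazinylidene]propanoate (C=N geometry not defined) | COC(=O)C(C)=NN(c1cc(Br)cc(Br)c1)S(=O)(=O)c1ccc(C)cc1
F3 | step 5 | methyl 4,6-dibromo-1-tosyl-1H-indole-2-carboxylate | COC(=O)c1cc2c(Br)cc(Br)cc2n1S(=O)(=O)c1ccc(C)cc1
F4 | step 8 | 4,6-dibromo-1H-indole | Brc1cc(Br)c2cc[nH]c2c1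
F5 | step 8 | 3,4,6-tribromo-1H-indole | Brc1cc(Br)c2c(Br)c[nH]c2c1
F6 | step 2 | 1,3,5-tribromo-2-(methoxymethoxy)benzene | COCOc1c(Br)cc(Br)cc1Br
F7 | step 2 | [3,5-dibromo-2-(methoxymethoxy)phenyl]magnesium chloride | COCOc1c(Br)cc(Br)cc1[Mg]Cl
F8 | step 2 | [3,5-dibromo-2-(methoxymethoxy)phenyl]trimethylsilane | COCOc1c(Br)cc(Br)cc1[Si](C)(C)C
F9 | step 2 | 2,4-dibromo-6-(trimethylsilyl)phenol | Oc1c(Br)cc(Br)cc1[Si](C)(C)C
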